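## The problem

The target is a fully substituted cyclohex-2-enone. Numbering the ring C1 (ketone), C2 (enamide nitrogen), C3, C4 (tertiary carbinol), C5 and C6 (oxirane), every ring carbon carries a heteroatom or a side chain, and the only fused ring is the three-membered ether. Two all-E trienes are attached: a 10-methylundeca-2,4,6-trienoyl group on the C2 nitrogen, and a hepta-2,4,6-trienamide running from C4 to a 2-amino-3-hydroxycyclopent-2-enone. Both are linear chains that can be made apart and joined by C–N and C–C coupling. The stereocentres C4, C5 and C6 are contiguous (4S,5S,6R in this numbering). The oxirane fixes C5 and C6 as a cis pair, so the real tasks are the absolute sense of that pair and placing the C4 hydroxyl on the opposite face. A protected cis-diol on C5/C6 can do both, because it blocks one ring face and forces oxygen onto C4 from the other. The epoxy ketone will not stand hard nucleophiles or long exposure to base, the tertiary allylic alcohol dislikes strong acid, the trienes are sensitive to light, oxidants and iodine, and the cyclopentenone enol is an acid, so the polyenes belong at the end. The enabling feature is the ring's oxygen pattern: C1 and C4 are oxygenated 1,4 across C2=C3 and C4 has no hydrogen, so a C1–O–O–C4 bridge can unravel only to the C1 ketone and the C4 alcohol. With the cis oxygens on C5/C6 this is the pattern of an arene cis-dihydrodiol whose substituent is the C4 side chain.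

## Retrosynthesis

**Lower triene, C5′–C6′ bond.** Target 32 is cut between the second and third alkene of the lower chain into vinylstannane 31 and iododienamide 15. A Stille coupling joins two E sp2 carbons under neutral conditions and keeps both geometries. The neighbouring cuts are worse: forming the cyclopentenone amide last needs acyl activation beside an epoxy ketone and a tertiary alcohol, and an olefination at C4 needs a carbonyl the ring does not have. The cut removes five carbons and the acidic enol from the core. The forward step must tolerate the free enol of 15 and the oxirane.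

**Iododienamide 15.** The amide bond is cut to acid 13 and amine hydrochloride 10. Acid 13 comes from ester 12, made by Takai olefination of the commercial aldehyde ester 11, which sets the 4E iodoalkene next to an existing E enoate. Amine 10 comes from cyclopentane-1,3-dione 8 by C2 nitration (9) and hydrogenation. All are short, flat operations on achiral material.

**Vinylstannane 31 to alkyne 30.** The C–Sn and C–H bonds are removed to leave a terminal alkyne. An ethynyl group is the smallest two-carbon precursor of an E-vinyl metal and is inert to everything the ring must go through earlier. The forward hydrostannation must place tin on the terminal carbon, which the quaternary C4 enforces, and must leave the enone alone.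

**Oxirane, C6–O bond.** Epoxide 30 is traced to the cis-triol 26 through C6 sulfonate 27, bromohydrin 28 and silyl epoxide 29. A cis-diol cannot close directly, so C6 is inverted twice (sulfonate to bromide, then closure by the C5 oxygen) and the oxirane ends on the face the diol occupied. The more common route through a trans-bromo ester was set aside: cleaving an ester on C5 with base, in a ketone whose C6–H is α to the carbonyl and β to that ester, invites E1cB loss of the ester. With a free C5 hydroxyl no such leaving group exists. The same methanolic carbonate removes the alkynyl silicon, so the cap costs no separate step.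

**C2–N bond.** Triol 26 comes from acetonide 25, which is cut at nitrogen into iodoenone 24 and the primary trienamide 7 (copper-catalysed Goldberg amidation). This brings in the whole upper chain in one convergent step, after all oxidative chemistry. Acylation of a free 2-amino enone would need a separate amination first. The coupling demands that the alkyne be capped (otherwise copper acetylide chemistry competes) and that the base be mild, because C6–H of the acetonide ketone is enolisable. Amide 7 is built from 4-methylpentanal 1 by two Horner–Wadsworth–Emmons reactions (phosphonates 2 and 6) through ester 3, alcohol 4 and aldehyde 5.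

**C2–I and the peroxide.** Iodoenone 24 comes from enone 23 by α-iodination. Enone 23 is the Kornblum–DeLaMare product of endoperoxide 22, and only C1 carries a hydrogen, so no regiochemical choice exists.

**Key cut, C1–O and C4–O.** Endoperoxide 22 is cut into diene acetonide 21 and dioxygen 17. This (4+2) cycloaddition installs both remaining ring oxygens, closes the 1,2-dioxane bridge and sets C4 (and, transiently, C1) anti to the dioxolane. The precursor is a flat diene with only the two enzyme-derived stereocentres. The step needs facial selectivity only.

**Diene 21.** The silicon cap is removed to give alkyne 20, the acetonide (from 2,2-dimethoxypropane 19) to give diol 18, and the two C–O bonds of 18 to give phenylacetylene 16 and dioxygen 17 through enzymatic cis-dihydroxylation. The enzyme supplies C5 and C6 in the required absolute sense, and all six ring carbons plus the two alkyne carbons come from one commodity arene.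

## Roads not taken

**Alternative 1:** carbene-catalysed ring closure at C4–C5. The ring is cut between C4 and C5 to the acyclic keto aldehyde A1. A chiral aminoindanol-derived triazolium carbene would turn the aldehyde into its Breslow intermediate, which adds to the ynone carbonyl and closes the ring as the α-hydroxy ketone A2, with C4 set by the catalyst.
- Merits: catalytic, no fermentation or photochemistry, either enantiomer available, and the quaternary carbinol is made directly.
- Weak points: A2 has only one of the three stereocentres and the wrong oxidation level almost everywhere. C5 is a ketone, C6 a methylene, C1 a ketal and C2–C3 saturated. Reaching the level of 24 needs a diastereoselective C5 reduction, regioselective C6 oxygenation, dehydrogenation at C2–C3 and oxirane closure, each a separate selectivity problem. An ynone is also an untested acceptor next to the usual aryl and alkyl ketones.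
- Comparison: the chosen plan reaches 23, with C1, C4, C5 and C6 all at the right oxidation level and configuration, in five steps from 16. Alternative 1 is better in scalability and in free choice of enantiomer. The chosen plan answers with far fewer redox corrections.

**Alternative 2:** desymmetrising epoxidation. Both C–O bonds of the oxirane are cut, giving the achiral quinol silyl ether A3. tert-Butyl hydroperoxide anion paired with N-benzylcinchoninium or N-benzylcinchonidinium chloride (Weitz–Scheffer epoxidation under phase transfer, with the salt selected for the drawn configuration) would epoxidise one of the two enantiotopic enone double bonds, anti to the silyloxy group, to give A4.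
- Merits: this is the shortest road. A4 has C4, C5 and C6 in one step from a compound a few steps from simple aromatics. It needs no diol-to-oxirane detour, and the remaining enone can be iodinated and amidated as in the chosen route.
- Weak points: everything rests on the catalyst telling apart two enone arms that differ only in their relation to a remote quaternary centre carrying ethynyl and silyloxy groups. The sense and level of that selectivity cannot be predicted with confidence, and a second epoxidation can follow. The C–N coupling would then run on an epoxy ketone.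
- Comparison: in step count Alternative 2 is clearly better, about six steps shorter to the level of 30. The chosen plan answers with certainty of configuration: the enzyme gives one enantiomer, and anti addition to the acetonide face is a property of the substrate, not of a catalyst. If the desymmetrisation were shown to be selective, it would be the preferred route.

**Alternative 3:** chiral pool with Ferrier carbocyclisation. The C2–C3 bond is cut and C4–C6 are mapped onto C2–C4 of D-glucose A5. PdCl2 in aqueous dioxane would hydrate the enol ether of the 2-C-alkynyl hex-5-enopyranoside A6. The released ketone enolate adds to the anomeric aldehyde, and MsCl/Et3N dehydrates the ketol to enone A7.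
- Merits: cheap chiral pool and a well-established ring construction. The C5 and C6 oxygens arrive trans, so the oxirane closes with a single inversion where the chosen plan needs two.
- Weak points: the route to A6 is long (differentiating three hydroxyls, oxidation at C2, acetylide addition, 6-deoxygenation to the enol ether). C4 depends on the acetylide entering the 2-ulose from the axial side. Four protecting groups must be placed and removed.
- Comparison: Alternative 3 matches the chosen plan in certainty of absolute configuration and beats it at the oxirane closure. It loses by roughly double the linear length and by an extra selectivity at C4 that the cycloaddition settles by geometry.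

Key step: step 13

Conventions: core numbering as in the first section. β is the ring face of the C5/C6 oxygens; α is the opposite face, which carries the C4 hydroxyl.

Assumption: toluene dioxygenase oxidises phenylacetylene at the 2,3-bond with the same absolute sense as other monosubstituted benzenes, giving the (1S,2R)-diol.

## Route

### Upper chain (trienamide 7)

Step 1
Reactants: 1 4-methylpentanal; 2 triethyl 4-phosphonocrotonate (ethyl (E)-4-(diethoxyphosphoryl)but-2-enoate)
Product: 3 ethyl (2E,4E)-8-methylnona-2,4-dienoate
Conditions: LiN(SiMe3)2, THF, −78 °C to 0 °C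
Reagents that add atoms: none
Why: Vinylogous Horner–Wadsworth–Emmons olefination; the stabilised phosphonate anion gives the new C4=C5 bond E and the crotonate alkene stays E.

Step 2
Reactants: 3 ethyl (2E,4E)-8-methylnona-2,4-dienoate
Product: 4 (2E,4E)-8-methylnona-2,4-dien-1-ol
Conditions: i-Bu2AlH, CH2Cl2, −78 °C; aq. KNaC4H4O6 work-up
Reagents that add atoms: none
Why: 1,2-Reduction of a conjugated ester by an aluminium hydride; the diene is not touched.

Step 3
Reactants: 4 (2E,4E)-8-methylnona-2,4-dien-1-ol
Product: 5 (2E,4E)-8-methylnona-2,4-dienal
Conditions: MnO2, CH2Cl2, rt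
Reagents that add atoms: none
Why: Selective oxidation of an allylic alcohol by MnO2 without over-oxidation or alkene isomerisation.

Step 4
Reactants: 5 (2E,4E)-8-methylnona-2,4-dienal; 6 diethyl (carbamoylmethyl)phosphonate (2-(diethoxyphosphoryl)acetamide)
Product: 7 (2E,4E,6E)-10-methylundeca-2,4,6-trienamide
Conditions: KOt-Bu, THF, 0 °C to rt
Reagents that add atoms: none
Why: Horner–Wadsworth–Emmons olefination with an amide-stabilised phosphonate; E-selective and delivers the primary amide needed for the C–N coupling directly.

### Lower chain (iododienamide 15)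

Step 5
Reactants: 8 cyclopentane-1,3-dione
Product: 9 2-nitrocyclopentane-1,3-dione (enol form, 3-hydroxy-2-nitrocyclopent-2-en-1-one)
Conditions: fuming HNO3, Et2O, 0 °C
Reagents that add atoms: nitric acid, O[N+](=O)[O-]
Why: Electrophilic nitration of the enol of a cyclic 1,3-dione at C2, its only nucleophilic carbon.

Step 6
Reactants: 9 2-nitrocyclopentane-1,3-dione
Product: 10 2-amino-3-hydroxycyclopent-2-en-1-one hydrochloride
Conditions: H2 (1 atm), Pd/C (palladium metal on carbon), HCl, MeOH, rt
Reagents that add atoms: hydrogen chloride, Cl
Why: Catalytic hydrogenation of the nitro group; trapping the amine as its hydrochloride prevents self-condensation of the amino dione.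

Step 7
Reactants: 11 ethyl (E)-4-oxobut-2-enoate
Product: 12 ethyl (2E,4E)-5-iodopenta-2,4-dienoate
Conditions: CHI3, CrCl2, THF, 0 °C
Reagents that add atoms: iodoform, IC(I)I
Why: Takai olefination; the geminal dichromium species formed from iodoform and CrCl2 (divalent chromium) adds to the aldehyde and eliminates to the E iodoalkene, and the E enoate is untouched.

Step 8
Reactants: 12 ethyl (2E,4E)-5-iodopenta-2,4-dienoate
Product: 13 (2E,4E)-5-iodopenta-2,4-dienoic acid
Conditions: LiOH, THF–H2O, 0 °C to rt; then aq. HCl
Reagents that add atoms: lithium hydroxide, [Li+].[OH-]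
Why: Saponification of the ethyl ester; the vinyl iodide is inert to hydroxide at this temperature.

Step 9
Reactants: 13 (2E,4E)-5-iodopenta-2,4-dienoic acid; 10 2-amino-3-hydroxycyclopent-2-en-1-one hydrochloride
Product: 15 (2E,4E)-N-(2-hydroxy-5-oxocyclopent-1-en-1-yl)-5-iodopenta-2,4-dienamide, via acid chloride 14 (not isolated)
Conditions: (COCl)2, DMF (cat.), CH2Cl2, 0 °C to rt; concentrate; then 10, Et3N, DMF, 0 °C to rt
Reagents that add atoms: none
Why: Acyl chloride formation followed by N-acylation of the liberated amino enone; any O-acylated enol passes its acyl group on to nitrogen, and the diene geometry and C–I bond are unaffected.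

### Core and endgame

Step 10
Reactants: 16 phenylacetylene; 17 dioxygen
Product: 18 (1S,2R)-3-ethynylcyclohexa-3,5-diene-1,2-diol
Conditions: whole cells of E. coli JM109(pDTG601) expressing toluene dioxygenase, glucose-fed fermentation, pH 7, 30–35 °C
Reagents that add atoms: none
Why: Enzymatic arene cis-dihydroxylation; both atoms of one O2 go to the same face of the 2,3-bond, and the active site fixes the (1S,2R) configuration, which becomes C6 and C5 of the core.

Step 11
Reactants: 18 (1S,2R)-3-ethynylcyclohexa-3,5-diene-1,2-diol; 19 2,2-dimethoxypropane
Product: 20 (3aR,7aS)-4-ethynyl-2,2-dimethyl-3a,7a-dihydro-1,3-benzodioxole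
Conditions: p-TsOH·H2O (cat.), CH2Cl2, 0 °C
Reagents that add atoms: none
Why: Acid-catalysed transacetalisation closes the cis-fused dioxolane that will shield the β face; short contact with acid avoids dehydration to the phenol, and the product is kept cold against Diels–Alder dimerisation.

Step 12
Reactants: 20 (3aR,7aS)-4-ethynyl-2,2-dimethyl-3a,7a-dihydro-1,3-benzodioxole
Product: 21 (3aR,7aS)-2,2-dimethyl-4-[(trimethylsilyl)ethynyl]-3a,7a-dihydro-1,3-benzodioxole
Conditions: n-BuLi, THF, −78 °C; Me3SiCl, −78 °C to 0 °C
Reagents that add atoms: chlorotrimethylsilane, C[Si](C)(C)Cl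
Why: Deprotonation of the terminal alkyne, the only acidic C–H, and C-silylation; the cap keeps copper and base away from the alkyne until the C2–N bond has been made.

Step 13
Reactants: 21 (3aR,7aS)-2,2-dimethyl-4-[(trimethylsilyl)ethynyl]-3a,7a-dihydro-1,3-benzodioxole; 17 dioxygen
Product: 22 endoperoxide, 5β,6β-isopropylidenedioxy-4β-[(trimethylsilyl)ethynyl]-1α,4α-epidioxycyclohex-2-ene (a 2,3-dioxabicyclo[2.2.2]oct-5-ene with the O–O bridge anti to the dioxolane)
Conditions: O2, 5,10,15,20-tetraphenylporphyrin (cat.), visible light, CH2Cl2, −78 °C
Reagents that add atoms: none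
Why: Triplet tetraphenylporphyrin passes its energy to O2, and the singlet oxygen adds in a concerted, suprafacial (4+2) cycloaddition across the termini of the s-cis ring diene (core C1 and C4), making the C1–O and C4–O bonds together. The closest known reaction type is the photo-oxygenation of arene cis-dihydrodiol acetonides to bicyclic endoperoxides. The 1,2-dioxane ring is closed by the cycloaddition itself, as the two-atom bridge of the bicyclo[2.2.2]octene, so no separate cyclisation mode competes. Both new stereocentres (C1 and C4) are set by the cis-fused dioxolane, whose oxygens and inward methyl group cover the β face, so oxygen adds to the α face and the C4–O bond ends anti to the C5 and C6 oxygens. Facial selectivity is the only selectivity required, since O2 is symmetrical and the diene has one s-cis arrangement. The silylalkyne is inert to singlet oxygen, and the only allylic hydrogens are the electron-poor acetal C–H bonds, so an ene reaction is not expected. Working at −78 °C suppresses dimerisation of 21 and thermal rearrangement of the peroxide.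

Step 14
Reactants: 22 endoperoxide
Product: 23 4α-hydroxy-5β,6β-isopropylidenedioxy-4β-[(trimethylsilyl)ethynyl]cyclohex-2-en-1-one
Conditions: Et3N, CH2Cl2, 0 °C to rt
Reagents that add atoms: none
Why: Kornblum–DeLaMare rearrangement; the amine removes the only α-peroxy hydrogen (C1–H), the O–O bond breaks, C1 becomes the ketone and C4 the tertiary alcohol, and C4, C5 and C6 are not touched.

Step 15
Reactants: 23 4α-hydroxy-5β,6β-isopropylidenedioxy-4β-[(trimethylsilyl)ethynyl]cyclohex-2-en-1-one
Product: 24 4α-hydroxy-2-iodo-5β,6β-isopropylidenedioxy-4β-[(trimethylsilyl)ethynyl]cyclohex-2-en-1-one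
Conditions: I2, pyridine–CH2Cl2, 0 °C to rt
Reagents that add atoms: iodine, II
Why: α-Iodination of an enone by pyridine conjugate addition, iodination of the enolate at C2 and loss of pyridine; the reaction is established for cyclohexenones with a quaternary C4.

Step 16
Reactants: 24 the 2-iodo enone; 7 (2E,4E,6E)-10-methylundeca-2,4,6-trienamide
Product: 25 (2E,4E,6E)-N-{4α-hydroxy-5β,6β-isopropylidenedioxy-1-oxo-4β-[(trimethylsilyl)ethynyl]cyclohex-2-en-2-yl}-10-methylundeca-2,4,6-trienamide (core numbering)
Conditions: CuI (cat.), N,N′-dimethylethylenediamine (cat.), K2CO3, toluene, 50–60 °C, dark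
Reagents that add atoms: none
Why: Goldberg-type amidation of a vinyl iodide; monovalent copper with the diamine inserts into the activated C2–I bond and transfers the amidate, solid carbonate in toluene limits enolisation at C6, and the silyl cap rules out copper acetylide formation.

Step 17
Reactants: 25 the enamide acetonide
Product: 26 (2E,4E,6E)-N-{4α,5β,6β-trihydroxy-1-oxo-4β-[(trimethylsilyl)ethynyl]cyclohex-2-en-2-yl}-10-methylundeca-2,4,6-trienamide
Conditions: CF3CO2H–H2O, CH2Cl2, 0 °C
Reagents that add atoms: none
Why: Acid hydrolysis of the dioxolane; the enamide resists C-protonation because the iminium ion would sit next to the ketone, and ionisation at C4 is disfavoured by the electron-poor enone.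

Step 18
Reactants: 26 the triol
Product: 27 (2E,4E,6E)-N-{4α,5β-dihydroxy-6β-(4-nitrobenzenesulfonyloxy)-1-oxo-4β-[(trimethylsilyl)ethynyl]cyclohex-2-en-2-yl}-10-methylundeca-2,4,6-trienamide
Conditions: 4-O2NC6H4SO2Cl, Et3N, CH2Cl2, −20 °C to 0 °C
Reagents that add atoms: 4-nitrobenzenesulfonyl chloride, O=S(=O)(Cl)c1ccc(cc1)[N+](=O)[O-]
Why: Regioselective O-sulfonylation of the hydroxyl α to a carbonyl; C6–OH is the most acidic and least hindered, C5–OH is flanked by the quaternary C4 and C4–OH is tertiary, and C6 keeps its configuration because only the O–S bond forms.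

Step 19
Reactants: 27 the C6 sulfonate
Product: 30 (2E,4E,6E)-N-[5β,6β-epoxy-4β-ethynyl-4α-hydroxy-1-oxocyclohex-2-en-2-yl]-10-methylundeca-2,4,6-trienamide, via trans-bromohydrin 28 (not isolated), via silyl epoxide 29 (not isolated)
Conditions: LiBr, THF, 0 °C to rt; then K2CO3, MeOH, 0 °C to rt
Reagents that add atoms: none
Why: Bromide displaces the α-keto sulfonate by SN2 with inversion (C6–Br on the α face, anti to C5–OH); carbonate then lets the C5 alkoxide close the oxirane in a 3-exo-tet Williamson reaction with a second inversion at C6, so the ring oxygen sits on the β face the diol occupied, and the same methanolic carbonate cleaves the alkynyl C–Si bond. No ester has to be cleaved, so the C6 enolate has no good β leaving group, and any C6 epimer formed by bromide exchange re-equilibrates, since only the trans isomer can close.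

Step 20
Reactants: 30 the ethynyl epoxy enone
Product: 31 (2E,4E,6E)-N-{5β,6β-epoxy-4α-hydroxy-1-oxo-4β-[(E)-2-(tributylstannyl)ethenyl]cyclohex-2-en-2-yl}-10-methylundeca-2,4,6-trienamide
Conditions: Bu3SnH, PdCl2(PPh3)2 (cat.), THF, 0 °C
Reagents that add atoms: tributyltin hydride, CCCC[SnH](CCCC)CCCC
Why: Palladium-catalysed syn hydrostannation of a terminal alkyne (zerovalent palladium formed in the flask); the quaternary propargylic carbon sends tin to the terminal carbon, syn addition gives the E alkene, and alkyne insertion is much faster than hydride transfer to the hindered enone.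

Step 21
Reactants: 31 the vinylstannane; 15 (2E,4E)-N-(2-hydroxy-5-oxocyclopent-1-en-1-yl)-5-iodopenta-2,4-dienamide
Product: 32 (2E,4E,6E)-N-[(1R,5S,6S)-5-hydroxy-5-[(1E,3E,5E)-7-[(2-hydroxy-5-oxocyclopent-1-en-1-yl)amino]-7-oxohepta-1,3,5-trien-1-yl]-2-oxo-7-oxabicyclo[4.1.0]hept-3-en-3-yl]-10-methylundeca-2,4,6-trienamide (the target; 4S,5S,6R in core numbering)
Conditions: PdCl2(MeCN)2 (cat.), DMF, rt, dark
Reagents that add atoms: none
Why: Stille coupling of an E-vinylstannane with an E-vinyl iodide under a phosphine-free divalent-palladium precatalyst; both alkene geometries are retained and the neutral medium spares the oxirane, the tertiary alcohol and the acidic enol.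

## Compound list

1 | 4-methylpentanal | CC(C)CCC=O | starting material
2 | triethyl 4-phosphonocrotonate | CCOC(=O)/C=C/CP(=O)(OCC)OCC | starting material
3 | ethyl (2E,4E)-8-methylnona-2,4-dienoate | CC(C)CC/C=C/C=C/C(=O)OCC | intermediate
4 | (2E,4E)-8-methylnona-2,4-dien-1-ol | CC(C)CC/C=C/C=C/CO | intermediate
5 | (2E,4E)-8-methylnona-2,4-dienal | CC(C)CC/C=C/C=C/C=O | intermediate
6 | diethyl (carbamoylmethyl)phosphonate | CCOP(=O)(CC(N)=O)OCC | starting material
7 | (2E,4E,6E)-10-methylundeca-2,4,6-trienamide | CC(C)CC/C=C/C=C/C=C/C(N)=O | intermediate
8 | cyclopentane-1,3-dione | O=C1CCC(=O)C1 | starting material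
9 | 2-nitrocyclopentane-1,3-dione (enol form) | O=C1CCC(O)=C1[N+](=O)[O-] | intermediate
10 | 2-amino-3-hydroxycyclopent-2-en-1-one hydrochloride | NC1=C(O)CCC1=O.Cl | intermediate
11 | ethyl (E)-4-oxobut-2-enoate | CCOC(=O)/C=C/C=O | starting material
12 | ethyl (2E,4E)-5-iodopenta-2,4-dienoate | CCOC(=O)/C=C/C=C/I | intermediate
13 | (2E,4E)-5-iodopenta-2,4-dienoic acid | OC(=O)/C=C/C=C/I | intermediate
14 | (2E,4E)-5-iodopenta-2,4-dienoyl chloride (formed and used in the flask) | O=C(Cl)/C=C/C=C/I | intermediate
15 | (2E,4E)-N-(2-hydroxy-5-oxocyclopent-1-en-1-yl)-5-iodopenta-2,4-dienamide | O=C(/C=C/C=C/I)NC1=C(O)CCC1=O | intermediate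
16 | phenylacetylene | C#Cc1ccccc1 | starting material
17 | dioxygen | O=O | starting material
18 | (1S,2R)-3-ethynylcyclohexa-3,5-diene-1,2-diol | C#CC1=CC=C[C@H](O)[C@@H]1O | intermediate
19 | 2,2-dimethoxypropane | COC(C)(C)OC | starting material
20 | (3aR,7aS)-4-ethynyl-2,2-dimethyl-3a,7a-dihydro-1,3-benzodioxole | C#CC1=CC=C[C@@H]2OC(C)(C)O[C@H]12 | intermediate
21 | (3aR,7aS)-2,2-dimethyl-4-[(trimethylsilyl)ethynyl]-3a,7a-dihydro-1,3-benzodioxole | C[Si](C)(C)C#CC1=CC=C[C@@H]2OC(C)(C)O[C@H]12 | intermediate
22 | endoperoxide: 5β,6β-isopropylidenedioxy-4β-[(trimethylsilyl)ethynyl]-1α,4α-epidioxycyclohex-2-ene | C[Si](C)(C)C#C[C@@]12C=C[C@@H](OO1)[C@@H]3OC(C)(C)O[C@H]23 | intermediate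
23 | 4α-hydroxy-5β,6β-isopropylidenedioxy-4β-[(trimethylsilyl)ethynyl]cyclohex-2-en-1-one | O=C1C=C[C@@](O)(C#C[Si](C)(C)C)[C@H]2OC(C)(C)O[C@@H]12 | intermediate
24 | 4α-hydroxy-2-iodo-5β,6β-isopropylidenedioxy-4β-[(trimethylsilyl)ethynyl]cyclohex-2-en-1-one | O=C1C(I)=C[C@@](O)(C#C[Si](C)(C)C)[C@H]2OC(C)(C)O[C@@H]12 | intermediate
25 | C2 trienamide of the acetonide enone (silylalkyne) | CC(C)CC/C=C/C=C/C=C/C(=O)NC1=C[C@@](O)(C#C[Si](C)(C)C)[C@H]2OC(C)(C)O[C@H]2C1=O | intermediate
26 | 4α,5β,6β-triol (silylalkyne, C2 trienamide) | CC(C)CC/C=C/C=C/C=C/C(=O)NC1=C[C@@](O)(C#C[Si](C)(C)C)[C@@H](O)[C@@H](O)C1=O | intermediate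
27 | 6β-(4-nitrobenzenesulfonyloxy)-4α,5β-diol | CC(C)CC/C=C/C=C/C=C/C(=O)NC1=C[C@@](O)(C#C[Si](C)(C)C)[C@@H](O)[C@@H](OS(=O)(=O)c2ccc(cc2)[N+](=O)[O-])C1=O | intermediate
28 | 6α-bromo-4α,5β-diol (trans-bromohydrin; formed and used in the flask) | CC(C)CC/C=C/C=C/C=C/C(=O)NC1=C[C@@](O)(C#C[Si](C)(C)C)[C@@H](O)[C@H](Br)C1=O | intermediate
29 | 5β,6β-epoxy-4α-hydroxy-4β-[(trimethylsilyl)ethynyl] enamide (formed and used in the flask) | CC(C)CC/C=C/C=C/C=C/C(=O)NC1=C[C@@](O)(C#C[Si](C)(C)C)[C@H]2O[C@H]2C1=O | intermediate
30 | 5β,6β-epoxy-4β-ethynyl-4α-hydroxy enamide | CC(C)CC/C=C/C=C/C=C/C(=O)NC1=C[C@@](O)(C#C)[C@H]2O[C@H]2C1=O | intermediate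
31 | 4β-[(E)-2-(tributylstannyl)ethenyl] epoxy enamide | CC(C)CC/C=C/C=C/C=C/C(=O)NC1=C[C@@](O)(/C=C/[Sn](CCCC)(CCCC)CCCC)[C@H]2O[C@H]2C1=O | intermediate
32 | target (4S,5S,6R in core numbering) | CC(C)CC/C=C/C=C/C=C/C(=O)NC1=C[C@@](O)(/C=C/C=C/C=C/C(=O)NC2=C(O)CCC2=O)[C@H]2O[C@H]2C1=O | target

## Step count and least certain steps

Total: 21 steps (4 for trienamide 7, 5 for iododienamide 15, 12 for the core and endgame). Longest linear sequence: 12 steps (steps 10–21, from phenylacetylene 16).

**Step 13 (key step).** The likely failures are Diels–Alder dimerisation of diene 21 before it meets singlet oxygen, and loss of the peroxide by thermal rearrangement or premature O–O cleavage during isolation. Fallback: set out from 21, photo-oxygenate at −78 °C and reduce in the same flask with thiourea to the cis-1,4-diol F1. Then oxidise only the secondary allylic C1 alcohol with MnO2 in CH2Cl2, which returns to the route at 23 without isolating a peroxide.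

**Step 16.** The carbonate base may enolise C6 and expel the C5 acetonide oxygen (E1cB opening of the dioxolane). Copper may also reduce the C–I bond faster than it couples the hindered iodoenone. Fallback: reverse the order so that no enolisable C6–H is present during the coupling.
- Set out from 24 and hydrolyse the acetonide (aqueous CF3CO2H) to the iodo triol F2.
- Sulfonylate C6–OH to the iodo nosylate F3.
- Displace with LiBr to the iodo bromohydrin F4 and close with K2CO3 in acetone (no methanol, silicon stays) to the iodo epoxy enone F5.
- Run the copper-catalysed amidation with 7 on F5, where C6 is an oxirane carbon and cannot enolise. This gives 29, which is desilylated with K2CO3 in MeOH to rejoin the route at 30.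

**Step 18.** Sulfonylation may occur at C5–OH as well or instead, or twice, if the acidity difference is smaller than expected. Fallback: set out from 26 and tie the cis-diol into the cyclic sulfite F6 (SOCl2, Et3N, CH2Cl2, −40 °C), which needs no choice between the two hydroxyls. LiBr in THF opens it at the α-keto carbon C6 with inversion, and aqueous work-up releases the C5 hydroxyl, giving 28. The route continues with K2CO3 in MeOH to 30.

**Step 19.** Substitution at the secondary C6 may be slow, leaving the sulfonate exposed to methoxide. The epoxy ketone may also be degraded by methanolic carbonate (opening at C6 or migration of the oxirane towards the C4 hydroxyl) during the slower C–Si cleavage. Fallback: set out from 27 and isolate 28 after the LiBr stage. Close the ring with Ag2O in THF (halide abstraction, no alkoxide base) to isolate 29, then remove silicon with catalytic AgNO3 in aqueous acetone, returning at 30. No new compound is involved.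

**Step 20.** Palladium hydride may transfer hydrogen to the enone or the trienamide instead of the alkyne, and some tin may add to the internal alkyne carbon. Fallback: set out from 30 and hydrosilylate with (EtO)3SiH and Pt2[(CH2=CHSiMe2)2O]3 (zerovalent platinum) with P(t-Bu)3, which is selective for terminal alkynes, to the (E)-vinyl(triethoxy)silane F7. Couple this with 15 in a fluoride-promoted Hiyama reaction (Bu4NF, Pd2(dba)3, THF, rt), which arrives directly at 32.

## Further compounds

F1 | step 13 | 1α,4α-dihydroxy-5β,6β-isopropylidenedioxy-4β-[(trimethylsilyl)ethynyl]cyclohex-2-ene (cis-1,4-diol) | O[C@@H]1C=C[C@@](O)(C#C[Si](C)(C)C)[C@H]2OC(C)(C)O[C@@H]12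
F2 | step 16 | 4α,5β,6β-trihydroxy-2-iodo-4β-[(trimethylsilyl)ethynyl]cyclohex-2-en-1-one (iodo triol) | O=C1C(I)=C[C@@](O)(C#C[Si](C)(C)C)[C@@H](O)[C@H]1O
F3 | step 16 | 4α,5β-dihydroxy-2-iodo-6β-(4-nitrobenzenesulfonyloxy)-4β-[(trimethylsilyl)ethynyl]cyclohex-2-en-1-one (iodo nosylate) | O=C1C(I)=C[C@@](O)(C#C[Si](C)(C)C)[C@@H](O)[C@H]1OS(=O)(=O)c2ccc(cc2)[N+](=O)[O-]
F4 | step 16 | 6α-bromo-4α,5β-dihydroxy-2-iodo-4β-[(trimethylsilyl)ethynyl]cyclohex-2-en-1-one (iodo bromohydrin) | O=C1C(I)=C[C@@](O)(C#C[Si](C)(C)C)[C@@H](O)[C@@H]1Br
F5 | step 16 | 5β,6β-epoxy-4α-hydroxy-2-iodo-4β-[(trimethylsilyl)ethynyl]cyclohex-2-en-1-one (iodo epoxy enone) | O=C1C(I)=C[C@@](O)(C#C[Si](C)(C)C)[C@H]2O[C@@H]12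
F6 | step 18 | 5β,6β-cyclic sulfite of triol 26 (mixture at sulfur) | CC(C)CC/C=C/C=C/C=C/C(=O)NC1=C[C@@](O)(C#C[Si](C)(C)C)[C@H]2OS(=O)O[C@H]2C1=O
F0 | step 19 | none | none
F7 | step 20 | 4β-[(E)-2-(triethoxysilyl)ethenyl] analogue of 31 | CC(C)CC/C=C/C=C/C=C/C(=O)NC1=C[C@@](O)(/C=C/[Si](OCC)(OCC)OCC)[C@H]2O[C@H]2C1=O
A1 | alternative 1 | 2-{2-[3-oxo-5-(triisopropylsilyl)pent-4-yn-1-yl]-1,3-dioxolan-2-yl}acetaldehyde | O=CCC1(CCC(=O)C#C[Si](C(C)C)(C(C)C)C(C)C)OCCO1
A2 | alternative 1 | 8-hydroxy-8-[(triisopropylsilyl)ethynyl]-1,4-dioxaspiro[4.5]decan-7-one (carbinol configured as C4 of the target) | C1C[C@@](O)(C#C[Si](C(C)C)(C(C)C)C(C)C)C(=O)CC12OCCO2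
A3 | alternative 2 | 4-(tert-butyldimethylsilyloxy)-4-ethynylcyclohexa-2,5-dien-1-one | C#CC1(O[Si](C)(C)C(C)(C)C)C=CC(=O)C=C1
A4 | alternative 2 | 4-(tert-butyldimethylsilyloxy)-5,6-epoxy-4-ethynylcyclohex-2-en-1-one (oxirane anti to the silyloxy group) | C1=C[C@@](O[Si](C)(C)C(C)(C)C)(C#C)[C@H]2O[C@H]2C1=O
A5 | alternative 3 | D-glucose (α-pyranose form) | OC[C@H]1O[C@H](O)[C@H](O)[C@@H](O)[C@@H]1O
A6 | alternative 3 | methyl 4-O-acetyl-2-O-(tert-butyldimethylsilyl)-6-deoxy-3-O-(4-methoxybenzyl)-2-C-[(triisopropylsilyl)ethynyl]-α-D-xylo-hex-5-enopyranoside (oxygens in the gluco arrangement) | CO[C@H]1OC(=C)[C@@H](OC(C)=O)[C@H](OCc2ccc(OC)cc2)[C@]1(O[Si](C)(C)C(C)(C)C)C#C[Si](C(C)C)(C(C)C)C(C)C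
A7 | alternative 3 | 6-acetoxy-4-(tert-butyldimethylsilyloxy)-5-(4-methoxybenzyloxy)-4-[(triisopropylsilyl)ethynyl]cyclohex-2-en-1-one | O=C1C=C[C@@](O[Si](C)(C)C(C)(C)C)(C#C[Si](C(C)C)(C(C)C)C(C)C)[C@@H](OCc2ccc(OC)cc2)[C@@H]1OC(C)=O
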